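**Plan**
1. Hardest point: the fully substituted carbinol carbon on ring B. CH3 and isohexyl must be told apart, and with the ortho phenol it ionises easily to an o-quinone methide, so no acidic step may follow its formation.
2. Retrosynthetic cuts, in order: the three ArO–Bn bonds; the C-1′(ring B)–CH2 bond (ring-A benzylzinc + ring-B aryl chloride); then, at the carbinol, the C–O and the C–isohexyl bond together, back to a 1-arylethyl carbamate and isohexyl–Bpin.
3. Enabling feature: the carbinol carbon is bonded directly to C-4′ of ring B and carries a CH3, so it is the α-carbon of a 1-arylethanol. Its benzylic C–H can be lithiated with retention, and its C–O bond can serve as the leaving group for a 1,2-shift from boron.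
4. Forward: 4′-chloro-2′-hydroxyacetophenone → benzyl ether → CBS reduction → carbamate → lithiation–borylation–oxidation (adds the whole C6 chain) → Negishi union with the ring-A benzylzinc → neutral hydrogenolysis.
5. Stereochemistry: the CBS reduction sets an (R)-secondary carbinol; the stereospecific 1,2-metallate rearrangement relays it to the (S)-quaternary carbinol. Ring-A regiochemistry is bought with 2-hydroxy-3-methoxy-5-methylbenzaldehyde.

Key step: step 5

Remark: the carbinol carbon of the given SMILES is read as (S) (OH > ring B > CH2 > CH3); compounds 1, 5 and 11 are taken as catalogue compounds.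

**Step 1**
Reactants: 1 1-(4-chloro-2-hydroxyphenyl)ethan-1-one
Product: 2 1-[2-(benzyloxy)-4-chlorophenyl]ethan-1-one
Conditions: BnBr, K2CO3, DMF, 60 °C
Reagents that add atoms: benzyl bromide, BrCc1ccccc1
Why: Williamson etherification of the only acidic OH; benzyl is chosen because it should tolerate s-BuLi at −78 °C and leaves at the end without acid.

**Step 2**
Reactants: 2 1-[2-(benzyloxy)-4-chlorophenyl]ethan-1-one
Product: 3 (R)-1-[2-(benzyloxy)-4-chlorophenyl]ethan-1-ol
Conditions: (S)-Me-CBS (10 mol%), BH3·SMe2, THF, −20 °C; MeOH, then aq. NH4Cl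
Reagents that add atoms: none
Why: Corey–Bakshi–Shibata reduction; the (S)-oxazaborolidine·BH3 complex should bind the ketone with the aryl group as the large substituent and deliver hydride to the Si face, setting the (R)-carbinol.

**Step 3**
Reactants: 3 (R)-1-[2-(benzyloxy)-4-chlorophenyl]ethan-1-ol
Product: 4 (R)-1-[2-(benzyloxy)-4-chlorophenyl]ethyl N,N-diisopropylcarbamate
Conditions: iPr2NCOCl, Et3N, toluene, 90 °C
Reagents that add atoms: N,N-diisopropylcarbamoyl chloride, CC(C)N(C(C)C)C(Cl)=O
Why: O-carbamoylation of the secondary alcohol; no bond to the stereocentre is broken, and the hindered carbamate is the directing and leaving group needed in step 5.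

**Step 4**
Reactants: 5 4-methylpent-1-ene
Product: 6 4,4,5,5-tetramethyl-2-(4-methylpentyl)-1,3,2-dioxaborolane
Conditions: HBpin, [Ir(cod)Cl]2 (1.5 mol%), dppm (3 mol%), CH2Cl2, rt
Reagents that add atoms: pinacolborane, CC1(C)OBOC1(C)C
Why: Iridium-catalysed anti-Markovnikov hydroboration of a terminal alkene should give the linear primary pinacol boronate.

**Step 5**
Reactants: 4 (R)-1-[2-(benzyloxy)-4-chlorophenyl]ethyl N,N-diisopropylcarbamate; 6 4,4,5,5-tetramethyl-2-(4-methylpentyl)-1,3,2-dioxaborolane
Product: 10 (S)-2-[2-(benzyloxy)-4-chlorophenyl]-6-methylheptan-2-ol, via lithiated carbamate 7 (not isolated), via lithium boronate complex 8 (not isolated), via tertiary boronic ester 9 (not isolated)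
Conditions: s-BuLi (1.2 equiv), Et2O, −78 °C; then 6 (1.5 equiv), −78 °C; then MgBr2·OEt2/MeOH, −78 °C → rt; then 2 M NaOH, 30% H2O2, THF, 0 °C → rt
Reagents that add atoms: hydrogen peroxide, OO
Why: s-BuLi should remove the benzylic C–H of 4 (acidified by ring B, directed by Li–O=C chelation) with retention to give the configurationally stable 7; boronate 6 is then captured with retention to give ate complex 8, the isohexyl group migrates from boron to carbon anti to the departing carbamate (stereoinvertive 1,2-metallate shift) to give 9, and the C–B bond is oxidised with retention. The closest known reaction type is the lithiation–borylation of enantioenriched secondary benzylic carbamates with alkyl pinacol boronates followed by oxidation to tertiary alcohols. No ring is closed; the single new stereocentre is controlled only by the configuration of 4, the net result being replacement of H by isohexyl with retention of geometry, so that (R)-4 should give (S)-10. The step needs stereospecificity, which MgBr2/MeOH should secure by accelerating the 1,2-shift and protonating any lithiated carbamate released by reversal of 8 before it can racemise. It also needs benzylic lithiation to win over ring lithiation at C-3 (between OBn and Cl) and over deprotonation of OCH2Ph, which the carbamate-directed deprotonation in Et2O at −78 °C with only a slight excess of base should secure.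

**Step 6**
Reactants: 11 2-hydroxy-3-methoxy-5-methylbenzaldehyde
Product: 12 2,3-dihydroxy-5-methylbenzaldehyde
Conditions: BBr3 (2.5 equiv), CH2Cl2, −78 °C → rt; H2O
Reagents that add atoms: none
Why: Lewis-acid O-demethylation (bromide attacks the O-methyl of the boron-complexed ether); it is done here, before any acid-sensitive group exists.

**Step 7**
Reactants: 12 2,3-dihydroxy-5-methylbenzaldehyde
Product: 13 2,3-bis(benzyloxy)-5-methylbenzaldehyde
Conditions: BnBr (2.4 equiv), K2CO3, DMF, 60 °C
Reagents that add atoms: benzyl bromide, BrCc1ccccc1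
Why: double Williamson etherification puts the catechol under the same protecting group as ring B.

**Step 8**
Reactants: 13 2,3-bis(benzyloxy)-5-methylbenzaldehyde
Product: 14 [2,3-bis(benzyloxy)-5-methylphenyl]methanol
Conditions: NaBH4, MeOH/THF, 0 °C
Reagents that add atoms: none
Why: borohydride reduction of an aryl aldehyde; the benzyl ethers are inert.

**Step 9**
Reactants: 14 [2,3-bis(benzyloxy)-5-methylphenyl]methanol
Product: 15 1,2-bis(benzyloxy)-3-(chloromethyl)-5-methylbenzene
Conditions: SOCl2 (1.2 equiv), CH2Cl2, 0 °C → rt; used crude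
Reagents that add atoms: thionyl chloride, O=S(Cl)Cl
Why: chlorination of a benzylic alcohol through its chlorosulfite; the electron-rich benzylic chloride is taken on without purification.

**Step 10**
Reactants: 15 1,2-bis(benzyloxy)-3-(chloromethyl)-5-methylbenzene; 10 (S)-2-[2-(benzyloxy)-4-chlorophenyl]-6-methylheptan-2-ol
Product: 17 (S)-2-[2-(benzyloxy)-4-{[2,3-bis(benzyloxy)-5-methylphenyl]methyl}phenyl]-6-methylheptan-2-ol, via benzylzinc chloride 16 (not isolated)
Conditions: Zn dust, LiCl, THF, 25 °C; then 10 (0.6 equiv), Pd(OAc)2 (2 mol%), SPhos (4 mol%), THF, 50 °C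
Reagents that add atoms: none
Why: LiCl-promoted zinc insertion into the benzylic C–Cl bond followed by Negishi sp3–sp2 coupling; the biarylphosphine should allow oxidative addition into the aryl chloride, the benzylzinc should tolerate the hindered tertiary OH, and the remote stereocentre is untouched.

**Step 11**
Reactants: 17 (S)-2-[2-(benzyloxy)-4-{[2,3-bis(benzyloxy)-5-methylphenyl]methyl}phenyl]-6-methylheptan-2-ol
Product: 18 Asperchondol A, (S)-3-{[3-hydroxy-4-(2-hydroxy-6-methylheptan-2-yl)phenyl]methyl}-5-methylbenzene-1,2-diol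
Conditions: H2 (1 atm), 10% Pd/C, EtOAc, rt; filtration under argon
Reagents that add atoms: none
Why: hydrogenolysis of three aryl benzyl ethers under neutral conditions at room temperature, where the tertiary benzylic C–OH and the diarylmethane are expected to persist; no acid is used, so the carbinol stereocentre should not ionise.

**Compound list**
1 | 1-(4-chloro-2-hydroxyphenyl)ethan-1-one | CC(=O)c1ccc(Cl)cc1O | starting material
2 | 1-[2-(benzyloxy)-4-chlorophenyl]ethan-1-one | CC(=O)c1ccc(Cl)cc1OCc1ccccc1 | intermediate
3 | (R)-1-[2-(benzyloxy)-4-chlorophenyl]ethan-1-ol | C[C@@H](O)c1ccc(Cl)cc1OCc1ccccc1 | intermediate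
4 | (R)-1-[2-(benzyloxy)-4-chlorophenyl]ethyl N,N-diisopropylcarbamate | C[C@@H](OC(=O)N(C(C)C)C(C)C)c1ccc(Cl)cc1OCc1ccccc1 | intermediate
5 | 4-methylpent-1-ene | C=CCC(C)C | starting material
6 | 4,4,5,5-tetramethyl-2-(4-methylpentyl)-1,3,2-dioxaborolane | CC(C)CCCB1OC(C)(C)C(C)(C)O1 | intermediate
7 | (R)-1-[2-(benzyloxy)-4-chlorophenyl]-1-lithioethyl N,N-diisopropylcarbamate (lithiated carbamate) | C[C@@]([Li])(OC(=O)N(C(C)C)C(C)C)c1ccc(Cl)cc1OCc1ccccc1 | intermediate (not isolated)
8 | lithium (R)-{1-[2-(benzyloxy)-4-chlorophenyl]-1-[(diisopropylcarbamoyl)oxy]ethyl}(4-methylpentyl)(pinacolato)borate | C[C@@]([B-]1(CCCC(C)C)OC(C)(C)C(C)(C)O1)(OC(=O)N(C(C)C)C(C)C)c1ccc(Cl)cc1OCc1ccccc1.[Li+] | intermediate (not isolated)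
9 | (R)-2-{2-[2-(benzyloxy)-4-chlorophenyl]-6-methylheptan-2-yl}-4,4,5,5-tetramethyl-1,3,2-dioxaborolane | C[C@@](CCCC(C)C)(B1OC(C)(C)C(C)(C)O1)c1ccc(Cl)cc1OCc1ccccc1 | intermediate (not isolated)
10 | (S)-2-[2-(benzyloxy)-4-chlorophenyl]-6-methylheptan-2-ol | C[C@@](CCCC(C)C)(O)c1ccc(Cl)cc1OCc1ccccc1 | intermediate
11 | 2-hydroxy-3-methoxy-5-methylbenzaldehyde | Cc1cc(OC)c(O)c(C=O)c1 | starting material
12 | 2,3-dihydroxy-5-methylbenzaldehyde | Cc1cc(O)c(O)c(C=O)c1 | intermediate
13 | 2,3-bis(benzyloxy)-5-methylbenzaldehyde | Cc1cc(OCc2ccccc2)c(OCc2ccccc2)c(C=O)c1 | intermediate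
14 | [2,3-bis(benzyloxy)-5-methylphenyl]methanol | Cc1cc(OCc2ccccc2)c(OCc2ccccc2)c(CO)c1 | intermediate
15 | 1,2-bis(benzyloxy)-3-(chloromethyl)-5-methylbenzene | Cc1cc(OCc2ccccc2)c(OCc2ccccc2)c(CCl)c1 | intermediate
16 | {[2,3-bis(benzyloxy)-5-methylphenyl]methyl}zinc chloride | Cc1cc(OCc2ccccc2)c(OCc2ccccc2)c(C[Zn]Cl)c1 | intermediate (not isolated)
17 | (S)-2-[2-(benzyloxy)-4-{[2,3-bis(benzyloxy)-5-methylphenyl]methyl}phenyl]-6-methylheptan-2-ol | Cc1cc(OCc2ccccc2)c(OCc2ccccc2)c(Cc2ccc([C@@](C)(O)CCCC(C)C)c(OCc3ccccc3)c2)c1 | intermediate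
18 | Asperchondol A | Cc1cc(O)c(O)c(Cc2ccc([C@@](C)(O)CCCC(C)C)c(O)c2)c1 | target

**Count**
Total steps: 11. Longest linear sequence: 6 steps (1 → 2 → 3 → 4 → 10 → 17 → 18, or 11 → 12 → 13 → 14 → 15 → 17 → 18).

**Steps most likely to fail**

Step 5. Two processes threaten it. The congested ate complex 8 (ortho-benzyloxy aryl) may revert to the lithiated carbamate, which racemises on warming and erodes the stereospecificity. The base may also lithiate the ring between OBn and Cl instead of the benzylic position. The fallback sets out from 2 and comes back at 10, setting the tertiary C–O centre by reagent-controlled epoxidation. Horner–Wadsworth–Emmons olefination of 2 (triethyl phosphonoacetate, NaH, THF, reflux) should give ethyl (E)-3-[2-(benzyloxy)-4-chlorophenyl]but-2-enoate F1. DIBAL-H (CH2Cl2, −78 °C) should reduce it to (E)-3-[2-(benzyloxy)-4-chlorophenyl]but-2-en-1-ol F2. Sharpless epoxidation with Ti(OiPr)4, D-(−)-diethyl tartrate and t-BuOOH (4 Å sieves, CH2Cl2, −20 °C) should give [(2R,3R)-3-[2-(benzyloxy)-4-chlorophenyl]-3-methyloxiran-2-yl]methanol F3. Red-Al (THF, 0 °C) should deliver hydride from the alkoxide to C-2 and leave the benzylic C–O bond intact, giving (S)-3-[2-(benzyloxy)-4-chlorophenyl]butane-1,3-diol F4. Selective sulfonylation of the primary OH (TsCl, Et3N, cat. DMAP, CH2Cl2, 0 °C) should give (S)-3-[2-(benzyloxy)-4-chlorophenyl]-3-hydroxybutyl 4-methylbenzenesulfonate F5. Copper-catalysed coupling with isobutylmagnesium bromide (cat. Li2CuCl4, THF, −20 °C) completes the chain and returns to 10.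

Step 10. Oxidative addition into the electron-rich aryl chloride may be slow. The benzylzinc reagent could then be lost by Wurtz-type homocoupling or by protonation at the tertiary OH. The fallback sets out from 10 and 15 and comes back at 17, with the roles of the two partners reversed. Miyaura borylation of 10 (B2pin2, Pd2(dba)3/XPhos, KOAc, dioxane, 100 °C) should give (S)-2-[2-(benzyloxy)-4-(4,4,5,5-tetramethyl-1,3,2-dioxaborolan-2-yl)phenyl]-6-methylheptan-2-ol F6. Suzuki–Miyaura coupling of F6 with benzylic chloride 15 (Pd(dppf)Cl2, K3PO4, dioxane/H2O, 80 °C) should then give 17. This uses the easy oxidative addition into the benzylic C–Cl bond and needs no organozinc.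

Step 11. Once the ring-B phenol is unmasked on the catalyst, the tertiary benzylic hydroxyl may be lost by hydrogenolysis through an o-quinone methide. The hindered ring-B ether may also cleave incompletely. The fallback sets out from 17 and comes back at 18, and replaces surface hydrogenolysis by electron-transfer cleavage. Treatment of 17 with lithium naphthalenide (THF, −25 °C, excess) and a degassed NH4Cl quench under argon should fragment the three ArO–CH2Ph bonds as radical anions. The carbinol is then present as its lithium alkoxide, which cannot ionise to a quinone methide. No new isolated compound arises.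

**Further compounds**
F1 | step 5 | ethyl (E)-3-[2-(benzyloxy)-4-chlorophenyl]but-2-enoate | CCOC(=O)/C=C(\C)c1ccc(Cl)cc1OCc1ccccc1
F2 | step 5 | (E)-3-[2-(benzyloxy)-4-chlorophenyl]but-2-en-1-ol | OC/C=C(\C)c1ccc(Cl)cc1OCc1ccccc1
F3 | step 5 | [(2R,3R)-3-[2-(benzyloxy)-4-chlorophenyl]-3-methyloxiran-2-yl]methanol | Clc1ccc([C@@]2(C)O[C@@H]2CO)c(OCc2ccccc2)c1
F4 | step 5 | (S)-3-[2-(benzyloxy)-4-chlorophenyl]butane-1,3-diol | Clc1ccc([C@@](C)(O)CCO)c(OCc2ccccc2)c1
F5 | step 5 | (S)-3-[2-(benzyloxy)-4-chlorophenyl]-3-hydroxybutyl 4-methylbenzenesulfonate | Clc1ccc([C@@](C)(O)CCOS(=O)(=O)c2ccc(C)cc2)c(OCc2ccccc2)c1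
F6 | step 10 | (S)-2-[2-(benzyloxy)-4-(4,4,5,5-tetramethyl-1,3,2-dioxaborolan-2-yl)phenyl]-6-methylheptan-2-ol | CC1(C)OB(OC1(C)C)c1ccc([C@@](C)(O)CCCC(C)C)c(OCc2ccccc2)c1
F0 | step 11 | none | none
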